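**Plan**

1. Retrosynthesis: the MOM group is put back on the naphthol, the C1 carbinol is returned to a C1 ketone, and a methyl ester is placed on C3 as a removable activating group.
2. Enabling feature: C2 of the tetralin ring carries only hydrogens and lies between C1 (the carbonyl carbon at the ketone stage) and C3. Cutting C1–C2 and C2–C3 and deleting C2 therefore contracts the ring C1–C2–C3–C4–C4a–C8a to the five-membered ring of a 3-aryl-4-methoxyindan-1-one-2-carboxylate.
3. The indanone is cut at the ester (C-acylation), at the bond from the aryl-bearing carbon to the benzo ring (aryl–Cβ bond of a 2'-bromochalcone) and at the enone C=C (aldol), giving 2-bromo-3-methoxyacetophenone and a 2-formyl-1-naphthol MOM ether.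
4. Forward: the two arenes are joined as the chalcone chain, the five-membered ring closes by asymmetric reductive Heck cyclisation, zinc-carbenoid CH2 insertion expands it to the six-membered ketone, and the ester is removed by radical decarboxylation.
5. Stereochemistry: C4 (R) is set by the chiral Pd catalyst in the indanone closure and is a spectator afterwards; C1 (S) is set by a catalyst-controlled CBS reduction of the C1 ketone, giving the 1,4-trans alcohol.
6. Locants C1–C8a of the target are used for all six-ring compounds.

Key step: step 8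

Assumption: the sense of induction of the Pd/bisphosphine catalyst in step 6 is fixed by a first run, and the ligand antipode that leads to the (3R)-indanone is the one used.

**Route**

Step 1
Reactants: 1 8-methoxynaphthalen-1-ol
Product: 2 1-methoxy-8-(methoxymethoxy)naphthalene
Conditions: NaH, MOMCl, THF/DMF, 0 °C → rt
Reagents that add atoms: chloromethyl methyl ether, COCCl
Why: Williamson-type O-alkylation of the sodium naphthoxide should be clean because NaH breaks the peri O–H···OMe hydrogen bond, and the acetal formed tolerates every basic, organometallic, Pd and Zn step that follows.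

Step 2
Reactants: 2 1-methoxy-8-(methoxymethoxy)naphthalene
Product: 4 8-methoxy-1-(methoxymethoxy)naphthalene-2-carbaldehyde, via 2-lithio naphthalene 3 (not isolated)
Conditions: n-BuLi, TMEDA, Et2O, 0 °C; DMF, −78 °C → rt; aq. NH4Cl
Reagents that add atoms: N,N-dimethylformamide, CN(C)C=O
Why: Directed ortho-metalation, in which OMOM is the stronger director and C2 is its only ortho C–H, should give the 2-lithio species, which DMF formylates.

Step 3
Reactants: 5 2-bromo-3-methoxybenzaldehyde
Product: 6 1-(2-bromo-3-methoxyphenyl)ethan-1-ol (racemic)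
Conditions: MeMgBr, THF, 0 °C; aq. NH4Cl
Reagents that add atoms: methylmagnesium bromide, C[Mg]Br
Why: Grignard 1,2-addition to the aldehyde is faster than any Br/Mg exchange at 0 °C, and the racemic carbinol centre is destroyed in step 4.

Step 4
Reactants: 6 1-(2-bromo-3-methoxyphenyl)ethan-1-ol
Product: 7 1-(2-bromo-3-methoxyphenyl)ethan-1-one
Conditions: Dess–Martin periodinane, CH2Cl2, rt
Reagents that add atoms: none
Why: Dess–Martin oxidation of a secondary benzylic alcohol runs under neutral conditions that leave the aryl bromide and the methyl ether untouched.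

Step 5
Reactants: 7 1-(2-bromo-3-methoxyphenyl)ethan-1-one; 4 8-methoxy-1-(methoxymethoxy)naphthalene-2-carbaldehyde
Product: 8 (2E)-1-(2-bromo-3-methoxyphenyl)-3-[8-methoxy-1-(methoxymethoxy)naphthalen-2-yl]prop-2-en-1-one
Conditions: KOH, EtOH, 0 °C → rt
Reagents that add atoms: none
Why: Claisen–Schmidt condensation, in which only the methyl ketone can enolise and only the aldehyde is a good acceptor, should give the conjugated (E)-enone by E1cB loss of water, the MOM acetal being inert to hydroxide.

Step 6
Reactants: 8 (2E)-1-(2-bromo-3-methoxyphenyl)-3-[8-methoxy-1-(methoxymethoxy)naphthalen-2-yl]prop-2-en-1-one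
Product: 9 (3R)-4-methoxy-3-[8-methoxy-1-(methoxymethoxy)naphthalen-2-yl]-2,3-dihydro-1H-inden-1-one
Conditions: Pd(OAc)2 (5 mol%), 3,5-Xyl-MeO-BIPHEP (one enantiomer, 6 mol%), HCO2Na, DMF, 80 °C
Reagents that add atoms: none
Why: Asymmetric reductive Heck cyclisation (oxidative addition into C–Br, 5-endo carbopalladation at the enone β-carbon, release of the palladium enolate by formate with loss of CO2) should give the indanone, with C3 set in the carbopalladation by the chiral bisphosphine on cationic Pd, which differentiates the two enone faces.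

Step 7
Reactants: 9 (3R)-4-methoxy-3-[8-methoxy-1-(methoxymethoxy)naphthalen-2-yl]-2,3-dihydro-1H-inden-1-one; 10 dimethyl carbonate
Product: 11 methyl (3R)-4-methoxy-3-[8-methoxy-1-(methoxymethoxy)naphthalen-2-yl]-1-oxo-2,3-dihydro-1H-indene-2-carboxylate (C2 epimers and enol form)
Conditions: NaH, (MeO)2CO, THF, 65 °C; aq. NH4Cl
Reagents that add atoms: dimethyl carbonate, COC(=O)OC
Why: Crossed Claisen condensation of the sodium enolate with dimethyl carbonate is driven by formation of the stabilised β-keto ester enolate, C2 being the only enolisable position and C3–H not being acidic in the enolate, so C3 keeps its configuration.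

Step 8
Reactants: 11 methyl (3R)-4-methoxy-3-[8-methoxy-1-(methoxymethoxy)naphthalen-2-yl]-1-oxo-2,3-dihydro-1H-indene-2-carboxylate; 12 diiodomethane
Product: 15 methyl (4R)-5-methoxy-4-[8-methoxy-1-(methoxymethoxy)naphthalen-2-yl]-1-oxo-1,2,3,4-tetrahydronaphthalene-3-carboxylate (target numbering; C3 epimers), via ethylzinc enolate 13 (not isolated), via zinc cyclopropanolate 14 (not isolated)
Conditions: Et2Zn (1.1 equiv), CH2Cl2, 0 °C; then CF3CO2ZnCH2I (2.5 equiv, from Et2Zn, CF3CO2H, CH2I2), CH2Cl2, 0 °C → rt; aq. NH4Cl
Reagents that add atoms: diiodomethane, ICI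
Why: The ethylzinc enolate 13 is C-alkylated at the ester-bearing carbon by the electrophilic carbenoid, and the resulting zinc homoenolate adds to the adjacent C1 carbonyl to give the donor–acceptor cyclopropanolate 14, whose bond between the alkoxide carbon and the ester carbon (the former C1–C2 bond of the indanone) breaks to a six-ring zinc ester enolate that is protonated on work-up. The closest known reaction type is the zinc-carbenoid homologation of β-keto esters to γ-keto esters, which is established for cyclic β-keto esters as a one-carbon ring expansion. The only ring closed directly is the transient cyclopropane (3-exo-trig attack of the C–Zn bond on C=O); the six-membered ring arises from it by fragmentation of the shared bond of the bicyclo[3.1.0] alkoxide, so that the new CH2 becomes C2 with bonds to C1 and C3. No stereocentre that has to last is created: C3 forms as an epimer mixture and is erased in step 10, while C4 carries no charge at any stage and keeps its R configuration. The selectivity needed is insertion on the alkyl side of the ketone and not into the C1–C8a bond, and it is secured by the ester, which directs the carbenoid to the enolate carbon and makes the C1–C(ester) bond of 14 the only push–pull bond able to cleave. The trifluoroacetate carbenoid is chosen because the enolate carbon is flanked by the bulky C3 aryl group, and its amount and the reaction time are kept low to avoid a second methylene transfer to the product enolate.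

Step 9
Reactants: 15 methyl (4R)-5-methoxy-4-[8-methoxy-1-(methoxymethoxy)naphthalen-2-yl]-1-oxo-1,2,3,4-tetrahydronaphthalene-3-carboxylate
Product: 16 (4R)-5-methoxy-4-[8-methoxy-1-(methoxymethoxy)naphthalen-2-yl]-1-oxo-1,2,3,4-tetrahydronaphthalene-3-carboxylic acid (target numbering; C3 epimers)
Conditions: LiOH·H2O, THF/MeOH/H2O, rt; 1 M HCl to pH 3–4, 0 °C
Reagents that add atoms: lithium hydroxide (aqueous), [Li+].[OH-]
Why: Saponification (BAc2) of the methyl ester should proceed without harm, since C3 may epimerise but is removed next, C4–H is not acidic under these conditions, and the MOM acetal survives base and the brief cold acidification.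

Step 10
Reactants: 16 (4R)-5-methoxy-4-[8-methoxy-1-(methoxymethoxy)naphthalen-2-yl]-1-oxo-1,2,3,4-tetrahydronaphthalene-3-carboxylic acid
Product: 18 (4R)-5-methoxy-4-[8-methoxy-1-(methoxymethoxy)naphthalen-2-yl]-3,4-dihydronaphthalen-1(2H)-one, via Barton ester 17 (not isolated)
Conditions: 1-hydroxypyridine-2(1H)-thione, DCC, CH2Cl2, 0 °C → rt, dark; then t-BuSH (excess), hν (tungsten lamp), rt
Reagents that add atoms: none
Why: Barton reductive decarboxylation, in which the thiohydroxamate ester fragments in a light-initiated chain to an acyloxy radical that loses CO2, should give a secondary C3 radical that excess t-BuSH quenches by hydrogen transfer faster than a 1,2-aryl shift from C4 can occur, leaving the C4 configuration untouched.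

Step 11
Reactants: 18 (4R)-5-methoxy-4-[8-methoxy-1-(methoxymethoxy)naphthalen-2-yl]-3,4-dihydronaphthalen-1(2H)-one
Product: 19 (1S,4R)-5-methoxy-4-[8-methoxy-1-(methoxymethoxy)naphthalen-2-yl]-1,2,3,4-tetrahydronaphthalen-1-ol (1,4-trans)
Conditions: (R)-Me-CBS (20 mol%), BH3·SMe2, THF, −20 → 0 °C; MeOH
Reagents that add atoms: none
Why: In the Corey–Bakshi–Shibata reduction the oxazaborolidine binds borane and the ketone anti to its larger aryl flank, so the (R)-catalyst should deliver hydride to the face that gives the (1S)-alcohol, as is general for 1-tetralones, under catalyst control that has to override the weak preference of the remote pseudoaxial C4 aryl group for the cis alcohol.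

Step 12
Reactants: 19 (1S,4R)-5-methoxy-4-[8-methoxy-1-(methoxymethoxy)naphthalen-2-yl]-1,2,3,4-tetrahydronaphthalen-1-ol
Product: 20 (1S,4R)-4-(1-hydroxy-8-methoxynaphthalen-2-yl)-5-methoxy-1,2,3,4-tetrahydronaphthalen-1-ol
Conditions: 3 M aq. HCl, THF, rt
Reagents that add atoms: none
Why: Acid-catalysed hydrolysis of the aryl MOM acetal via its oxocarbenium ion should be selective because the benzylic C1 alcohol does not ionise in dilute acid at room temperature, the ring methoxy group being meta to C8a and so unable to stabilise a C1 cation.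

**Compound list**

1 | 8-methoxynaphthalen-1-ol | COc1cccc2cccc(O)c12 | starting material
2 | 1-methoxy-8-(methoxymethoxy)naphthalene | COCOc1cccc2cccc(OC)c12 | intermediate
3 | [8-methoxy-1-(methoxymethoxy)naphthalen-2-yl]lithium (not isolated) | [Li]c1ccc2cccc(OC)c2c1OCOC | intermediate
4 | 8-methoxy-1-(methoxymethoxy)naphthalene-2-carbaldehyde | O=Cc1ccc2cccc(OC)c2c1OCOC | intermediate
5 | 2-bromo-3-methoxybenzaldehyde | COc1cccc(C=O)c1Br | starting material
6 | 1-(2-bromo-3-methoxyphenyl)ethan-1-ol (racemic) | COc1cccc(C(C)O)c1Br | intermediate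
7 | 1-(2-bromo-3-methoxyphenyl)ethan-1-one | COc1cccc(C(C)=O)c1Br | intermediate
8 | (2E)-1-(2-bromo-3-methoxyphenyl)-3-[8-methoxy-1-(methoxymethoxy)naphthalen-2-yl]prop-2-en-1-one | COc1cccc(C(=O)/C=C/c2ccc3cccc(OC)c3c2OCOC)c1Br | intermediate
9 | (3R)-4-methoxy-3-[8-methoxy-1-(methoxymethoxy)naphthalen-2-yl]-2,3-dihydro-1H-inden-1-one | COc1cccc2c1[C@@H](c1ccc3cccc(OC)c3c1OCOC)CC2=O | intermediate
10 | dimethyl carbonate | COC(=O)OC | starting material
11 | methyl (3R)-4-methoxy-3-[8-methoxy-1-(methoxymethoxy)naphthalen-2-yl]-1-oxo-2,3-dihydro-1H-indene-2-carboxylate (C2 epimers and enol form) | COc1cccc2c1[C@@H](c1ccc3cccc(OC)c3c1OCOC)C(C(=O)OC)C2=O | intermediate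
12 | diiodomethane | ICI | starting material
13 | ethylzinc enolate of 11 (not isolated; aryl-bearing centre as in 11) | COc1cccc2c1[C@@H](c1ccc3cccc(OC)c3c1OCOC)C(C(=O)OC)=C2O[Zn]CC | intermediate
14 | zinc cyclopropanolate from 13, the trifluoroacetatozinc alkoxide of methyl 6a-hydroxy-1,1a,6,6a-tetrahydrocyclopropa[a]indene-1a-carboxylate carrying the aryl and methoxy groups of 11 (not isolated; ring-fusion centres unassigned) | COc1cccc2c1[C@@H](c1ccc3cccc(OC)c3c1OCOC)C1(C(=O)OC)CC21O[Zn]OC(=O)C(F)(F)F | intermediate
15 | methyl (4R)-5-methoxy-4-[8-methoxy-1-(methoxymethoxy)naphthalen-2-yl]-1-oxo-1,2,3,4-tetrahydronaphthalene-3-carboxylate (target numbering; C3 epimers) | COc1cccc2c1[C@@H](c1ccc3cccc(OC)c3c1OCOC)C(C(=O)OC)CC2=O | intermediate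
16 | (4R)-5-methoxy-4-[8-methoxy-1-(methoxymethoxy)naphthalen-2-yl]-1-oxo-1,2,3,4-tetrahydronaphthalene-3-carboxylic acid (target numbering; C3 epimers) | COc1cccc2c1[C@@H](c1ccc3cccc(OC)c3c1OCOC)C(C(=O)O)CC2=O | intermediate
17 | 2-thioxopyridin-1(2H)-yl ester of 16 (Barton ester; not isolated) | COc1cccc2c1[C@@H](c1ccc3cccc(OC)c3c1OCOC)C(C(=O)ON1C=CC=CC1=S)CC2=O | intermediate
18 | (4R)-5-methoxy-4-[8-methoxy-1-(methoxymethoxy)naphthalen-2-yl]-3,4-dihydronaphthalen-1(2H)-one | COc1cccc2c1[C@@H](c1ccc3cccc(OC)c3c1OCOC)CCC2=O | intermediate
19 | (1S,4R)-5-methoxy-4-[8-methoxy-1-(methoxymethoxy)naphthalen-2-yl]-1,2,3,4-tetrahydronaphthalen-1-ol | COc1cccc2c1[C@@H](c1ccc3cccc(OC)c3c1OCOC)CC[C@@H]2O | intermediate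
20 | (1S,4R)-4-(1-hydroxy-8-methoxynaphthalen-2-yl)-5-methoxy-1,2,3,4-tetrahydronaphthalen-1-ol | COc1cccc2c1[C@@H](c1ccc3cccc(OC)c3c1O)CC[C@@H]2O | target

**Step count**

Total: 12 steps. Longest linear sequence: 10 steps (steps 1, 2, 5–12, or equally 3, 4, 5–12).

**Steps most likely to fail**

Step 6. The 5-endo carbopalladation at a di-ortho-substituted aryl–palladium may be slow, so that hydride capture wins (hydrodebromination, conjugate reduction of the enone), and the ortho-substituted naphthyl group may erode facial selectivity. The fallback replaces the Pd/hydride manifold by rhodium-catalysed arylation without any reductant. Setting out from 7, Miyaura borylation (B2pin2, Pd(dppf)Cl2, KOAc, dioxane, 80 °C) would give 1-[3-methoxy-2-(4,4,5,5-tetramethyl-1,3,2-dioxaborolan-2-yl)phenyl]ethan-1-one F1. Claisen–Schmidt condensation of this with 4 would give the boronate chalcone (2E)-1-[3-methoxy-2-(4,4,5,5-tetramethyl-1,3,2-dioxaborolan-2-yl)phenyl]-3-[8-methoxy-1-(methoxymethoxy)naphthalen-2-yl]prop-2-en-1-one F2. Rh(I)-catalysed asymmetric intramolecular 1,4-addition (chiral bisphosphine or phosphoramidite, aq. K3PO4, toluene; B→Rh transmetalation, enone insertion, protonolysis) would then close the ring, and the route is rejoined at 9.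

Step 8. C-alkylation of the enolate carbon next to the bulky C3 aryl group may be sluggish, the product zinc enolate may take up a second methylene (methylation at C3), and the zinc Lewis acids may cost the MOM group. The fallback is the Dowd–Beckwith radical ring expansion, which forms the same two bonds through radicals instead of organozinc species. Setting out from 11, C-alkylation with CH2Br2 (K2CO3, DMF) would give methyl (3R)-2-(bromomethyl)-4-methoxy-3-[8-methoxy-1-(methoxymethoxy)naphthalen-2-yl]-1-oxo-2,3-dihydro-1H-indene-2-carboxylate F3. Bu3SnH/AIBN (slow addition, benzene, 80 °C) would generate the primary radical, which attacks the ketone 3-exo and undergoes β-scission to the ester-stabilised C3 radical; reduction of this rejoins the route at 15.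

Step 11. The substrate's own preference for hydride attack anti to the pseudoaxial C4 aryl group (cis alcohol) opposes the catalyst, so facial selectivity may be poor in this mismatched pairing. The fallback uses the matched reduction and then inverts C1. Setting out from 18, reduction with (S)-Me-CBS/BH3·SMe2 (or a bulky hydride) would give the cis alcohol (1R,4R)-5-methoxy-4-[8-methoxy-1-(methoxymethoxy)naphthalen-2-yl]-1,2,3,4-tetrahydronaphthalen-1-ol F4. Mitsunobu inversion (4-nitrobenzoic acid, PPh3, DIAD, THF) would give (1S,4R)-5-methoxy-4-[8-methoxy-1-(methoxymethoxy)naphthalen-2-yl]-1,2,3,4-tetrahydronaphthalen-1-yl 4-nitrobenzoate F5, and methanolysis (K2CO3, MeOH) rejoins the route at 19.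

**Further compounds**

F1 | step 6 | 1-[3-methoxy-2-(4,4,5,5-tetramethyl-1,3,2-dioxaborolan-2-yl)phenyl]ethan-1-one | COc1cccc(C(C)=O)c1B1OC(C)(C)C(C)(C)O1
F2 | step 6 | (2E)-1-[3-methoxy-2-(4,4,5,5-tetramethyl-1,3,2-dioxaborolan-2-yl)phenyl]-3-[8-methoxy-1-(methoxymethoxy)naphthalen-2-yl]prop-2-en-1-one | COc1cccc(C(=O)/C=C/c2ccc3cccc(OC)c3c2OCOC)c1B1OC(C)(C)C(C)(C)O1
F3 | step 8 | methyl (3R)-2-(bromomethyl)-4-methoxy-3-[8-methoxy-1-(methoxymethoxy)naphthalen-2-yl]-1-oxo-2,3-dihydro-1H-indene-2-carboxylate (C2 unassigned) | COc1cccc2c1[C@@H](c1ccc3cccc(OC)c3c1OCOC)C(CBr)(C(=O)OC)C2=O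
F4 | step 11 | (1R,4R)-5-methoxy-4-[8-methoxy-1-(methoxymethoxy)naphthalen-2-yl]-1,2,3,4-tetrahydronaphthalen-1-ol | COc1cccc2c1[C@@H](c1ccc3cccc(OC)c3c1OCOC)CC[C@H]2O
F5 | step 11 | (1S,4R)-5-methoxy-4-[8-methoxy-1-(methoxymethoxy)naphthalen-2-yl]-1,2,3,4-tetrahydronaphthalen-1-yl 4-nitrobenzoate | COc1cccc2c1[C@@H](c1ccc3cccc(OC)c3c1OCOC)CC[C@@H]2OC(=O)c1ccc(cc1)[N+](=O)[O-]
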